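- Slowness costs substrate in these set-ups: at the common charge, a substrate molecule is consumed by self-condensation at 0.753 s⁻¹, faster than it could meet catalyst intermediate C, at 0.0738 s⁻¹, even with the catalyst charge entirely in that form.

| flask | substrate | coupling partner | free catalyst | remark | time |
|---|---|---|---|---|---|
| Wednesday's | 0.067 M | 0.0871 M | 1.4 mM | one stirred flow tank at steady state, fed with the mixture as stated, mean residence time 2.5 min |  |
| Saturday's | 0.067 M | 0.0871 M | 1.4 mM | a single well-mixed tank run continuously and read at steady state, 7.50 min in it on average |  |
| Friday's | 0.067 M | 0.0871 M | 1.4 mM | everything together in a closed stirred flask, run for 2.5 min | 2.5 min |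
| Sunday's | 0.067 M | 0.0871 M | 1.4 mM | a tube with plug flow, the mixed feed as stated, residence time 2.5 min | 2.5 min |

    coupling partner + free catalyst ⇌ catalyst intermediate A (K1 = 10.1 L mol⁻¹, k1 = 28.9 L mol⁻¹ s⁻¹)
    catalyst intermediate A → catalyst intermediate B (k2 = 0.747 s⁻¹)
    catalyst intermediate B → by-product + catalyst intermediate C (k3 = 115 s⁻¹)
    substrate + catalyst intermediate C ⇌ catalyst intermediate D (K4 = 12.8 L mol⁻¹, k4 = 52.7 L mol⁻¹ s⁻¹)
    catalyst intermediate D → free catalyst + target (k5 = 2.83 s⁻¹)
    2 substrate → self-condensation product (k6 = 5.62 L mol⁻¹ s⁻¹)

- in percentages every species weighs as the substrate in it: one self-condensation product counts as two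
- two of one species on the left: rate k times its square, two consumed each time
- the stated concentrations are those of everything mixed, before any reaction; amounts are the same in each set-up
- run time (Friday's): 2.5 min

* the set-up with the highest amount of target at the outlet or at the end, in percent of the substrate put in ("none" if the first two lie within 2 percentage points) (Wednesday's / Saturday's / Friday's / Sunday's / none)
* amount of target at the outlet or at the end, in percent of the substrate put in, Wednesday's
* amount of target at the outlet or at the end, in percent of the substrate put in, Saturday's
* amount of target at the outlet or at the end, in percent of the substrate put in, Friday's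
* amount of target at the outlet or at the end, in percent of the substrate put in, Sunday's

- Follow one substrate molecule. Once bound as catalyst intermediate D, it goes on to target with chance 40.7%, the forward rate constant over forward plus return, so productive capture has the constant 21.5 L mol⁻¹ s⁻¹.
- This reckoning by hand takes catalyst intermediate C as the resting state and sets productive capture by the catalyst charge against self-condensation. They tie at 2.67 mM. This even-odds concentration is the substrate level at which a molecule's chance of reaching target is one half; at concentration c(substrate), the chance is the even-odds concentration over the sum of that concentration and c(substrate).
- Sunday's tube and Wednesday's tank look nearly the same, with one charge and one time, 2.5 min, on average in Wednesday's tank. Sunday's tube starts at 25.1 times the even-odds concentration, where the chance is 3.84%, and substrate then falls through the lower levels. Averaging the chance over that fall gives a ceiling for Sunday's of 13.0%. Friday's closed flask follows the same equations, so its ceiling is 13.0%.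
- Wednesday's tank dilutes its feed at once. Its balance gives a substrate level of 4.88 mM, so each reacting molecule has a chance of 35.4%, and the ceiling is 32.8%.
- For Saturday's tank, with 7.50 min on average, the same balance gives 2.48 mM, and its ceiling is 50.0%. The ranking by ceilings puts Saturday's first.
- These are ceilings, since the catalyst enters free and must pass through catalyst intermediate A, which falls back faster than it goes on.
- The forecast names Saturday's, with 23.6% (22% to 25%) for Wednesday's, 42.2% (40% to 44%) for Saturday's, and 7% (6% to 8%) for Friday's. For Sunday's it gives 7% (6% to 8%). Its grounds: “The stirred tanks hold substrate at a few mM, where the catalytic route competes far better”. Its ranking matches this reckoning, but its figures are lower, as for Saturday's.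
- The simulation puts Saturday's first with 42.3%, then Wednesday's with 23.6%, while Friday's and Sunday's give 6.92% and 6.92%. Saturday's tank read 0.00267 M of substrate, close to the even-odds concentration. Sunday's tube charged with 0.017 M of substrate starts at 6.37 times that concentration, giving a ceiling of 31.4%; that tube ended with 22.2% of its charged substrate as target.

The numbers are those of an exercise; no experiment stands behind them.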